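All constants are invented; the result is computed.

A neighbouring flask differing in its capture agent, 0.013 M in place of 0.0500 M, raises the question of what that charge costs in product.

starting material 0.050 M (fed, over 6.0 h); reagent 0.0550 M; protic impurity 1.00 mM; capture agent 0.0500 M; free catalyst 7.5 mM; time 30 h; the fed solution adds 0.25 times the starting volume

* which holds at 30 h: what has brought the reaction to rest, or that it has not come to rest (no working catalyst is left / the reagent has run out first / forward and back rates have come level / all of the starting material has reacted / it is still moving)
* conversion of starting material at 30 h
* amount of product at 30 h, in percent of the starting material charged
* amount of trapped intermediate at 30 h, in percent of the starting material charged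

- charges are per starting volume, the dose included; the dosed solution carries all of it
- the reaction counts as stopped when no species that holds the starting material changes by six tenths of a point or more over the second half of the time
- run time (flask): 30 h

    starting material + free catalyst → catalyst intermediate A (k1 = 0.225 M⁻¹ min⁻¹)
    starting material + protic impurity → quenched substrate (k2 = 9.46 M⁻¹ min⁻¹)
    catalyst intermediate B ⇌ released group + catalyst intermediate C (K3 = 0.0273 M, k3 = 0.392 min⁻¹)
    catalyst intermediate C → free catalyst + product (k4 = 0.0492 min⁻¹)
    catalyst intermediate A + capture agent → trapped intermediate (k5 = 0.165 M⁻¹ min⁻¹)
    reagent + catalyst intermediate A → catalyst intermediate B (k6 = 0.684 M⁻¹ min⁻¹)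

The catalyst turns by way of catalyst intermediate A, which either takes up reagent, with constant 0.684 M⁻¹ min⁻¹, and goes on towards product, or takes up capture agent, with constant 0.165 M⁻¹ min⁻¹, and leaves the round as trapped intermediate. Both rates are first order in catalyst intermediate A, and the feed dilutes reagent and capture agent alike. Dividing one rate by the other therefore removes time, volume and catalyst. With b and τ the fractions of the reagent and capture agent charges left, the integral is b = τ^S, where S is the selectivity factor, the ratio of the two constants, 4.15.

Each catalyst trapped takes up one capture agent, so with the whole catalyst charge trapped τ falls to 85.0% and b to 51.0%. Product is then bounded by the reagent spent, 53.9%, and trapped intermediate by the catalyst charge, 15.0%. Adding the 2.00% of starting material quenched by protic impurity bounds conversion, 70.9%.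

This reckoning tells where the flask ends, not when. The binding of starting material to free catalyst has a half-life of 6.8 h with the catalyst held at its charge, yet the catalyst runs down meanwhile. How near these ceilings the flask stands at 30 h stays open in this reckoning.

The forecast gave it is still moving, with conversion 55%, product 40% and trapped intermediate 10.5%, holding that “some catalyst and plenty of starting material and reagent remain”.

The simulation gives it is still moving, with conversion 57.7%, product 43.4% and trapped intermediate 11.5%.

The trapping of catalyst intermediate A by capture agent is the main reason this flask's conversion stands at 57.7%, for without that step the run reaches 80.2%. In this flask at 30.0 h, the 88% of capture agent left gives through S a reagent fraction of 60.3%, and 60% stands there. In the neighbour with 0.013 M of capture agent, the 81% left gives 40.9% through the same S, and that flask holds 41% of its reagent, with product at 64.3%.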